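The tetrahydrofuran ring (O1, C2, C3, C4, C5; C3 carries the carbinol carbon, C4 the benzyl group) is cut at O1–C2 and C3–C4. This exploits two hidden features: O1–C2–C3–C(OH) is a β-alkoxy carbonyl array, and the C4 benzyl group is a reduced styrene. One chiral amine therefore joins an open-chain cinnamyl-type alcohol and acrolein. Iminium oxa-Michael addition makes O1–C2. Photoredox oxidation of the resulting enamine and 5-exo radical closure onto the styrene make C3–C4. Thiol hydrogen transfer ends a redox-neutral (3+2) annulation that sets both ring stereocentres. Arylation to the ketone, Felkin–Anh reduction and desilylation follow.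

Key step: step 3

Remark: compounds 1, 4 and 8 and both enantiomers of the amine catalyst are taken to be commercial.

Step 1
Reactants: 1 sinapaldehyde [(E)-3-(4-hydroxy-3,5-dimethoxyphenyl)prop-2-enal]
Product: 2 (E)-3-[4-(tert-butyldimethylsilyloxy)-3,5-dimethoxyphenyl]prop-2-enal
Conditions: TBSCl, imidazole, DMF, 23 °C
Reagents that add atoms: tert-butyldimethylsilyl chloride, CC(C)(C)[Si](C)(C)Cl
Why: Imidazole-promoted silyl ether formation at the only OH group masks a phenol that would otherwise act as a hydrogen donor and electron donor in step 3.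

Step 2
Reactants: 2 (E)-3-[4-(tert-butyldimethylsilyloxy)-3,5-dimethoxyphenyl]prop-2-enal
Product: 3 (E)-3-[4-(tert-butyldimethylsilyloxy)-3,5-dimethoxyphenyl]prop-2-en-1-ol
Conditions: i-Bu2AlH, CH2Cl2, −78 °C; then aqueous work-up
Reagents that add atoms: none
Why: 1,2-Reduction of an enal by an electrophilic aluminium hydride at low temperature should leave the E-alkene and the aryl silyl ether untouched.

Step 3
Reactants: 3 (E)-3-[4-(tert-butyldimethylsilyloxy)-3,5-dimethoxyphenyl]prop-2-en-1-ol; 4 acrolein
Product: 7 (3R,4R)-4-[4-(tert-butyldimethylsilyloxy)-3,5-dimethoxybenzyl]tetrahydrofuran-3-carbaldehyde, via enamine 5 (not isolated), via oxa-Michael aldehyde 6 (not isolated)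
Conditions: 4 (1.5 equiv, slow addition), (R)-2-[diphenyl(trimethylsilyloxy)methyl]pyrrolidine (20 mol %), PhCO2H (20 mol %), [Ir(Fmppy)2(dtbbpy)]PF6 (1 mol %), 2,4,6-triisopropylbenzenethiol (15 mol %), DME, 0 °C, blue LEDs, argon
Reagents that add atoms: none
Why: Proposed new method: the amine and 4 form an iminium ion, the primary allylic OH of 3 adds reversibly to its CH2 terminus (O1–C2) to give enamine 5 (hydrolysed resting form 6), the photoexcited iridium complex oxidises 5 to an electrophilic enaminyl radical cation that attacks the styrene carbon remote from the arene (C3–C4), the benzylic radical takes H from the thiol, the thiyl radical is reduced by the reduced photocatalyst and protonated, and hydrolysis frees 7 and the amine, so that 3 and 4 combine without loss of any atom. The closest known reaction types are the amine/PdCl2 co-catalysed dynamic oxa-Michael/carbocyclisation of propargylic alcohols with enals, which shows that a reversible amine-mediated oxa-Michael step can be drained by an irreversible ring closure, and the photoredox/enamine/thiol α-alkylation of aldehydes with tethered olefins, which is the second half of the cascade; only their merger on acrolein is new. The tetrahydrofuran ring closes in the 5-exo-trig mode. C3 is set by the CPh2(OSiMe3) group of the (R)-amine, which blocks one face of the E-configured radical cation (the (S)-amine is known to direct C–C bond formation at enamines to the opposite face, which here would give 3S), and C4 is set relative to C3 by a chair-like transition state with the styryl arm pseudo-equatorial and anti to the bulky iminium carbon, hence trans. The step needs oxidation of the enamine in the presence of the trioxygenated styrene, secured by the much lower oxidation potential of the enamine and a weakly oxidising photocatalyst, and it needs attack at the distal alkene carbon, secured by the polarity match with the electron-rich arene and by benzylic stabilisation. Thiol that is lost to 4 by thia-Michael addition should be returned, since oxidation of the enamine of that adduct leads to β-scission into thiyl radical and acrolein iminium ion, and slow addition of 4 keeps this drain and acrolein polymerisation small.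

Step 4
Reactants: 8 4-bromo-2,6-dimethoxyphenol
Product: 9 (4-bromo-2,6-dimethoxyphenoxy)(tert-butyl)dimethylsilane
Conditions: TBSCl, imidazole, DMF, 23 °C
Reagents that add atoms: tert-butyldimethylsilyl chloride, CC(C)(C)[Si](C)(C)Cl
Why: Silyl ether formation removes the acidic phenol proton so that the aryl bromide can be turned into a Grignard reagent.

Step 5
Reactants: 9 (4-bromo-2,6-dimethoxyphenoxy)(tert-butyl)dimethylsilane; 7 (3R,4R)-4-[4-(tert-butyldimethylsilyloxy)-3,5-dimethoxybenzyl]tetrahydrofuran-3-carbaldehyde
Product: 12 [4-(tert-butyldimethylsilyloxy)-3,5-dimethoxyphenyl]{(3R,4R)-4-[4-(tert-butyldimethylsilyloxy)-3,5-dimethoxybenzyl]tetrahydrofuran-3-yl}methanone, via aryl Grignard reagent 10 (not isolated), via bromomagnesium alkoxide 11 (not isolated)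
Conditions: 9, Mg turnings, LiCl, THF, 25 °C; then 7, −20 °C; then PhCHO, 25 °C; aqueous work-up
Reagents that add atoms: none
Why: Grignard addition is followed in the same flask by a magnesium Oppenauer oxidation, in which the electron-rich benzylic alkoxide 11 passes its carbinol hydride to benzaldehyde through a six-membered transition state; the carbinol centre is erased on purpose because the Felkin–Anh and chelate models both predict the wrong epimer for direct aryl addition, and C3 stays in its thermodynamically preferred trans arrangement.

Step 6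
Reactants: 12 [4-(tert-butyldimethylsilyloxy)-3,5-dimethoxyphenyl]{(3R,4R)-4-[4-(tert-butyldimethylsilyloxy)-3,5-dimethoxybenzyl]tetrahydrofuran-3-yl}methanone
Product: 13 (S)-[4-(tert-butyldimethylsilyloxy)-3,5-dimethoxyphenyl]{(3R,4R)-4-[4-(tert-butyldimethylsilyloxy)-3,5-dimethoxybenzyl]tetrahydrofuran-3-yl}methanol
Conditions: LiBH(s-Bu)3, THF, −78 °C; then pH 7 buffer
Reagents that add atoms: none
Why: Felkin–Anh-controlled hydride addition: with the branched ring carbon C4 perpendicular to the carbonyl plane, C2H2–O1 next to the carbonyl oxygen (a lithium 1,3-chelate has the same shape) and the C3 hydrogen next to the aryl group, the bulky borohydride attacks anti to C4 and should give the S carbinol, while the ring stereocentres are untouched at −78 °C.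

Step 7
Reactants: 13 (S)-[4-(tert-butyldimethylsilyloxy)-3,5-dimethoxyphenyl]{(3R,4R)-4-[4-(tert-butyldimethylsilyloxy)-3,5-dimethoxybenzyl]tetrahydrofuran-3-yl}methanol
Product: 14 (S)-(4-hydroxy-3,5-dimethoxyphenyl)[(3R,4R)-4-(4-hydroxy-3,5-dimethoxybenzyl)tetrahydrofuran-3-yl]methanol (target)
Conditions: n-Bu4NF, AcOH, THF, 0 °C
Reagents that add atoms: none
Why: Fluoride cleaves both aryl silyl ethers, and the acetic acid buffer keeps the medium near neutral so that the 4-hydroxybenzylic alcohol should neither ionise to a quinone methide nor to a benzylic cation, leaving all three stereocentres intact.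

Compound list
1 | sinapaldehyde, (E)-3-(4-hydroxy-3,5-dimethoxyphenyl)prop-2-enal | COc1cc(/C=C/C=O)cc(OC)c1O | starting material
2 | (E)-3-[4-(tert-butyldimethylsilyloxy)-3,5-dimethoxyphenyl]prop-2-enal | COc1cc(/C=C/C=O)cc(OC)c1O[Si](C)(C)C(C)(C)C | intermediate
3 | (E)-3-[4-(tert-butyldimethylsilyloxy)-3,5-dimethoxyphenyl]prop-2-en-1-ol | COc1cc(/C=C/CO)cc(OC)c1O[Si](C)(C)C(C)(C)C | intermediate
4 | acrolein | C=CC=O | starting material
5 | E-enamine of aldehyde 6 with (R)-2-[diphenyl(trimethylsilyloxy)methyl]pyrrolidine (not isolated) | C[Si](C)(C)OC(c1ccccc1)(c1ccccc1)[C@H]1CCCN1/C=C/COC/C=C/c1cc(OC)c(O[Si](C)(C)C(C)(C)C)c(OC)c1 | intermediate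
6 | 3-{[(E)-3-(4-(tert-butyldimethylsilyloxy)-3,5-dimethoxyphenyl)prop-2-en-1-yl]oxy}propanal (not isolated) | O=CCCOC/C=C/c1cc(OC)c(O[Si](C)(C)C(C)(C)C)c(OC)c1 | intermediate
7 | (3R,4R)-4-[4-(tert-butyldimethylsilyloxy)-3,5-dimethoxybenzyl]tetrahydrofuran-3-carbaldehyde | COc1cc(C[C@H]2COC[C@@H]2C=O)cc(OC)c1O[Si](C)(C)C(C)(C)C | intermediate
8 | 4-bromo-2,6-dimethoxyphenol | COc1cc(Br)cc(OC)c1O | starting material
9 | (4-bromo-2,6-dimethoxyphenoxy)(tert-butyl)dimethylsilane | COc1cc(Br)cc(OC)c1O[Si](C)(C)C(C)(C)C | intermediate
10 | [4-(tert-butyldimethylsilyloxy)-3,5-dimethoxyphenyl]magnesium bromide (not isolated) | COc1cc([Mg]Br)cc(OC)c1O[Si](C)(C)C(C)(C)C | intermediate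
11 | bromomagnesium alkoxide of the aryl adduct of 7, both carbinol epimers (not isolated) | COc1cc(C[C@H]2COC[C@@H]2C(O[Mg]Br)c2cc(OC)c(O[Si](C)(C)C(C)(C)C)c(OC)c2)cc(OC)c1O[Si](C)(C)C(C)(C)C | intermediate
12 | [4-(tert-butyldimethylsilyloxy)-3,5-dimethoxyphenyl]{(3R,4R)-4-[4-(tert-butyldimethylsilyloxy)-3,5-dimethoxybenzyl]tetrahydrofuran-3-yl}methanone | COc1cc(C[C@H]2COC[C@@H]2C(=O)c2cc(OC)c(O[Si](C)(C)C(C)(C)C)c(OC)c2)cc(OC)c1O[Si](C)(C)C(C)(C)C | intermediate
13 | (S)-[4-(tert-butyldimethylsilyloxy)-3,5-dimethoxyphenyl]{(3R,4R)-4-[4-(tert-butyldimethylsilyloxy)-3,5-dimethoxybenzyl]tetrahydrofuran-3-yl}methanol | COc1cc(C[C@H]2COC[C@@H]2[C@H](O)c2cc(OC)c(O[Si](C)(C)C(C)(C)C)c(OC)c2)cc(OC)c1O[Si](C)(C)C(C)(C)C | intermediate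
14 | (S)-(4-hydroxy-3,5-dimethoxyphenyl)[(3R,4R)-4-(4-hydroxy-3,5-dimethoxybenzyl)tetrahydrofuran-3-yl]methanol | COc1cc(C[C@H]2COC[C@@H]2[C@H](O)c2cc(OC)c(O)c(OC)c2)cc(OC)c1O | target

Total step count: 7. Longest linear sequence: 6 steps (steps 1, 2, 3, 5, 6, 7).

Steps most likely to fail

Step 3. Several processes may interfere:
- The cascade may stall because the thiol is drained by acrolein faster than it is returned.
- The oxa-Michael equilibrium may supply too little enamine.
- The benzylic radical may add to acrolein.
- Energy transfer may isomerise the styrene and weaken the trans selectivity.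

Any cis isomer must be removed by chromatography before step 5, because its later epimerisation at C3 would feed the enantiomeric trans series.

The fallback uses known chemistry, sets out from 3 and comes back at 7. It forms the two bonds in separate operations, so that acrolein and thiol never meet. PMe3-catalysed oxa-Michael addition of 3 to methyl acrylate should give methyl 3-{[(E)-3-(4-(tert-butyldimethylsilyloxy)-3,5-dimethoxyphenyl)prop-2-en-1-yl]oxy}propanoate F1. Half-reduction with i-Bu2AlH at −78 °C should give aldehyde 6, now isolated. Aldehyde 6 is then closed to 7 by the established photoredox/enamine/thiol intramolecular α-alkylation of aldehydes, with the same amine, photocatalyst and thiol.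

Step 5. Hydride transfer from the hindered alkoxide 11 to benzaldehyde may be slow or incomplete, and the basic medium may start aldol chemistry of benzaldehyde.

The fallback sets out from 9 and 7 and comes back at 12. It replaces the hydride-transfer oxidation by a separate oxidation of an isolated alcohol. Bromine–lithium exchange of 9 with n-BuLi at −78 °C should give [4-(tert-butyldimethylsilyloxy)-3,5-dimethoxyphenyl]lithium F2. Its addition to 7 should give the epimeric carbinol mixture F3. Oxidation of this mixture with Dess–Martin periodinane buffered with NaHCO3 should give 12.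

Step 6. Facial selectivity may be poor if the substrate bias of the ring is weaker than the model suggests.

The fallback sets out from 12 and comes back at 13. It moves the control element from the substrate to a chiral catalyst. A Corey–Bakshi–Shibata reduction with the (R)-B-methyl oxazaborolidine and BH3·SMe2 treats the aryl group as the large substituent. It should therefore deliver the S carbinol in the same sense as the substrate bias. No new compound arises (F0).

Further compounds
F1 | step 3 | methyl 3-{[(E)-3-(4-(tert-butyldimethylsilyloxy)-3,5-dimethoxyphenyl)prop-2-en-1-yl]oxy}propanoate | COC(=O)CCOC/C=C/c1cc(OC)c(O[Si](C)(C)C(C)(C)C)c(OC)c1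
F2 | step 5 | [4-(tert-butyldimethylsilyloxy)-3,5-dimethoxyphenyl]lithium | COc1cc([Li])cc(OC)c1O[Si](C)(C)C(C)(C)C
F3 | step 5 | [4-(tert-butyldimethylsilyloxy)-3,5-dimethoxyphenyl]{(3R,4R)-4-[4-(tert-butyldimethylsilyloxy)-3,5-dimethoxybenzyl]tetrahydrofuran-3-yl}methanol, mixture of carbinol epimers | COc1cc(C[C@H]2COC[C@@H]2C(O)c2cc(OC)c(O[Si](C)(C)C(C)(C)C)c(OC)c2)cc(OC)c1O[Si](C)(C)C(C)(C)C
F0 | step 6 | none | none
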